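**Plan**

1. Retrosynthetic cuts, in order: the two O–benzyl bonds on ring B; the C4a–C5 bond of ring A, which folds ring A back into a 2,3-dimethoxycyclobutenone on pyranone C6; the C8–C8a bond between that cyclobutenone and the pyranone (Stille); the pyranone ring itself (O1–C2 and C3–C4); the aryl–carbonyl bond of ring B.
2. Enabling feature: ring A carries OH, OMe, OMe, H on C5, C6, C7, C8. These map onto the carbonyl carbon, the two methoxy carbons and the sp3 CH of a squarate-derived cyclobutenone bound to C8a, and C8a=C4a is already a C=C bond of the γ-pyrone (ring C).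
3. Forward order: ring B is functionalised from 5-bromoresorcinol; ring C (the 4-pyranone) is built on its acid chloride; pyranone C6 is iodinated, stannylated and coupled with 4-chloro-2,3-dimethoxycyclobutenone; heating grows ring A; hydrogenolysis frees the ring B phenols.
4. Stereochemistry: the target is achiral. The only stereocentre on the way (C4 of the cyclobutenone) is carried as a racemate and is erased in the ring expansion.

Key step: step 13

Assumption: cyclobutenones 19, 20 and 21 are racemic and are handled cold and used promptly; nothing in the route depends on their configuration. TMP stands for 2,2,6,6-tetramethylpiperidide.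

**Route**

Step 1
Reactants: 1 5-bromobenzene-1,3-diol
Product: 2 1,3-bis(benzyloxy)-5-bromobenzene
Conditions: BnBr (2.2 equiv), K2CO3, DMF, 25 °C
Reagents that add atoms: benzyl bromide, BrCc1ccccc1
Why: Williamson etherification of both phenoxides with a reactive benzylic halide; the aryl bromide is inert under these conditions.

Step 2
Reactants: 2 1,3-bis(benzyloxy)-5-bromobenzene
Product: 4 2,4-bis(benzyloxy)-6-bromobenzaldehyde, via iminium chloride 3 (not isolated)
Conditions: POCl3, DMF, 0 to 90 °C; then ice–water
Reagents that add atoms: N,N-dimethylformamide, CN(C)C=O; water, O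
Why: Vilsmeier–Haack formylation should occur para to one benzyloxy group and ortho to the other (next to bromine), the site between the two ethers being the more crowded, as is usual for 1-bromo-3,5-dialkoxybenzenes; water hydrolyses the iminium salt to the aldehyde.

Step 3
Reactants: 4 2,4-bis(benzyloxy)-6-bromobenzaldehyde
Product: 6 2,4-bis(benzyloxy)-6-bromophenol, via aryl formate 5 (not isolated)
Conditions: mCPBA, CH2Cl2, 0 to 25 °C; then K2CO3 (cat.), MeOH, 25 °C
Reagents that add atoms: 3-chloroperoxybenzoic acid, O=C(OO)c1cccc(Cl)c1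
Why: Baeyer–Villiger (Dakin-type) oxidation, in which the electron-rich ortho/para-dialkoxyaryl group migrates in preference to hydrogen, followed by mild methanolysis of the formate.

Step 4
Reactants: 6 2,4-bis(benzyloxy)-6-bromophenol
Product: 7 1,5-bis(benzyloxy)-3-bromo-2-methoxybenzene
Conditions: MeI, K2CO3, DMF, 25 °C
Reagents that add atoms: iodomethane, CI
Why: Williamson O-methylation of the only free phenol fixes the future 2'-methoxy group next to the bromine.

Step 5
Reactants: 7 1,5-bis(benzyloxy)-3-bromo-2-methoxybenzene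
Product: 9 3,5-bis(benzyloxy)-2-methoxybenzoic acid, via aryllithium 8 (not isolated)
Conditions: n-BuLi, THF, −78 °C; then CO2; then 1 M HCl
Reagents that add atoms: carbon dioxide, O=C=O
Why: Bromine–lithium exchange at −78 °C is faster than benzylic deprotonation, the ortho-methoxy group stabilises the aryllithium, and carboxylation places the carbonyl carbon at C1'.

Step 6
Reactants: 9 3,5-bis(benzyloxy)-2-methoxybenzoic acid
Product: 10 3,5-bis(benzyloxy)-2-methoxybenzoyl chloride
Conditions: (COCl)2, DMF (cat.), CH2Cl2, 0 to 25 °C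
Reagents that add atoms: oxalyl chloride, O=C(Cl)C(=O)Cl
Why: Standard acid chloride formation under DMF catalysis; the crude chloride is used directly.

Step 7
Reactants: 10 3,5-bis(benzyloxy)-2-methoxybenzoyl chloride; 11 (E)-4-methoxybut-3-en-2-one
Product: 14 2-[3,5-bis(benzyloxy)-2-methoxyphenyl]-4H-pyran-4-one, via lithium dienolate 12 (not isolated), via enol ether diketone 13 (not isolated)
Conditions: LiN(SiMe3)2 (2.1 equiv), 11 (2.1 equiv), THF, −78 °C; then 10; then 1 M HCl; then CF3CO2H (cat.), toluene, 25 °C
Reagents that add atoms: none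
Why: Claisen-type C-acylation of the kinetic lithium enolate (the second equivalent takes up the acidic diketone proton), then acid-catalysed 6-endo oxa-Michael addition of the enol oxygen with loss of methanol, the standard route to 2-substituted 4-pyranones; benzyl ethers tolerate catalytic acid at 25 °C.

Step 8
Reactants: 14 2-[3,5-bis(benzyloxy)-2-methoxyphenyl]-4H-pyran-4-one
Product: 16 2-[3,5-bis(benzyloxy)-2-methoxyphenyl]-6-iodo-4H-pyran-4-one, via pyranonylzinc chloride 15 (not isolated)
Conditions: TMPZnCl·LiCl (1.3 equiv), THF, 25 °C; then I2, 0 °C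
Reagents that add atoms: iodine, II
Why: Directed zincation with a hindered zinc amide should remove the vinylic hydrogen next to the ring oxygen (C6–H), as with C2–H of chromones, and the covalent C–Zn bond should not trigger the ring opening typical of lithiated pyranones; iodinolysis then fixes the halogen at C6.

Step 9
Reactants: 16 2-[3,5-bis(benzyloxy)-2-methoxyphenyl]-6-iodo-4H-pyran-4-one
Product: 17 2-[3,5-bis(benzyloxy)-2-methoxyphenyl]-6-(trimethylstannyl)-4H-pyran-4-one
Conditions: Me3SnSnMe3 (1.5 equiv), Pd(PPh3)4 (5 mol %), toluene, 90 °C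
Reagents that add atoms: hexamethylditin, C[Sn](C)(C)[Sn](C)(C)C
Why: Palladium-catalysed stannylation of an alkenyl iodide with a distannane (zerovalent palladium inserts into the vinylogous acyl C–I bond, then tin transfer and reductive elimination); the excess of distannane should hold back homocoupling.

Step 10
Reactants: 18 dimethyl squarate
Product: 19 4-hydroxy-2,3-dimethoxycyclobut-2-en-1-one (racemic)
Conditions: LiAlH(OtBu)3 (1.05 equiv), THF, −78 °C; then cold water, rapid extraction
Reagents that add atoms: none
Why: 1,2-Reduction of one of the two equivalent carbonyls by a hindered hydride should stop at the mono-alcohol because the remaining carbonyl is a deactivated vinylogous ester; a neutral work-up avoids acid-induced loss of methanol, and the new stereocentre is racemic and needs no control.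

Step 11
Reactants: 19 4-hydroxy-2,3-dimethoxycyclobut-2-en-1-one
Product: 20 4-chloro-2,3-dimethoxycyclobut-2-en-1-one (racemic)
Conditions: PPh3, N-chlorosuccinimide, CH2Cl2, −20 to 0 °C; short silica plug, used at once
Reagents that add atoms: N-chlorosuccinimide, O=C1CCC(=O)N1Cl
Why: Appel-type deoxychlorination replaces OH by Cl through chloride attack at the allylic, α-keto carbon under neutral conditions, so no free acid is present to ionise C4 and expel methanol.

Step 12
Reactants: 17 2-[3,5-bis(benzyloxy)-2-methoxyphenyl]-6-(trimethylstannyl)-4H-pyran-4-one; 20 4-chloro-2,3-dimethoxycyclobut-2-en-1-one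
Product: 21 4-{6-[3,5-bis(benzyloxy)-2-methoxyphenyl]-4-oxo-4H-pyran-2-yl}-2,3-dimethoxycyclobut-2-en-1-one (racemic)
Conditions: Pd2(dba)3 (2.5 mol %), tri(2-furyl)phosphine (10 mol %), CuI (10 mol %), dioxane, 25 to 40 °C
Reagents that add atoms: none
Why: Stille coupling of a 4-chlorocyclobutenone with an alkenylstannane (oxidative addition of zerovalent palladium into the allylic, α-keto C–Cl bond, tin-to-palladium transfer assisted by CuI, reductive elimination at C4 so that the vinylogous ester stays conjugated); the low temperature should keep the four-membered ring closed until the next step.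

Step 13
Reactants: 21 4-{6-[3,5-bis(benzyloxy)-2-methoxyphenyl]-4-oxo-4H-pyran-2-yl}-2,3-dimethoxycyclobut-2-en-1-one
Product: 24 2-[3,5-bis(benzyloxy)-2-methoxyphenyl]-5-hydroxy-6,7-dimethoxy-4H-chromen-4-one, via dienylketene 22 (not isolated), via cyclohexadienone 23 (not isolated)
Conditions: toluene (dry, degassed, 0.01 M), 105 °C
Reagents that add atoms: none
Why: On heating, the cyclobutenone undergoes conrotatory 4π electrocyclic opening of its C1–C4 bond (future C5 and C8) to the dienylketene, whose electrophilic ketene carbon C5 and the enol-ether β-carbon C3 of the pyranone (future C4a) are joined by a thermal disrotatory 6π electrocyclisation that closes six-membered ring A through the new C4a–C5 bond; enolisation of the cyclohexadienone then gives the aromatic, hydrogen-bonded 5-hydroxychromone. The closest known reaction type is the thermal ring expansion of 4-alkenyl- and 4-heteroarylcyclobutenones to phenols (Moore-type benzannulation), with the C2=C3 bond of the γ-pyrone serving as the alkene arm. No stereocentre results, since C4 of 21 becomes the sp2 C8–H and the transient C4a centre of 23 is lost on tautomerisation. The step needs the pyranonyl group to rotate inward so that it lies cis to the ketene; because ring opening is reversible, the outward-rotated ketene re-closes to 21 and only the cis isomer is drained by cyclisation. Regiochemistry is fixed by the substrate, because the second neighbour of C8a is O1 and only C3 can accept the ketene, and the OH/OMe/OMe/H pattern is already written into the four-membered ring. High dilution in dry, degassed toluene should keep the ketene from dimerising or being trapped.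

Step 14
Reactants: 24 2-[3,5-bis(benzyloxy)-2-methoxyphenyl]-5-hydroxy-6,7-dimethoxy-4H-chromen-4-one
Product: 25 2-(3,5-dihydroxy-2-methoxyphenyl)-5-hydroxy-6,7-dimethoxy-4H-chromen-4-one
Conditions: H2 (1 atm), palladium on carbon (10 % Pd/C), EtOAc–MeOH, 25 °C
Reagents that add atoms: none
Why: Hydrogenolysis of the two aryl benzyl ethers; at 1 atm and 25 °C the chromone C2=C3 bond, the methyl ethers and the chelated 5-hydroxyl should remain, and the reaction is stopped after uptake of two equivalents.

**Compound list**

1 | 5-bromobenzene-1,3-diol | Oc1cc(O)cc(Br)c1 | starting material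
2 | 1,3-bis(benzyloxy)-5-bromobenzene | Brc1cc(OCc2ccccc2)cc(OCc2ccccc2)c1 | intermediate
3 | N-{[2,4-bis(benzyloxy)-6-bromophenyl]methylidene}-N-methylmethanaminium chloride | C[N+](C)=Cc1c(Br)cc(OCc2ccccc2)cc1OCc1ccccc1.[Cl-] | intermediate
4 | 2,4-bis(benzyloxy)-6-bromobenzaldehyde | O=Cc1c(Br)cc(OCc2ccccc2)cc1OCc1ccccc1 | intermediate
5 | 2,4-bis(benzyloxy)-6-bromophenyl formate | O=COc1c(Br)cc(OCc2ccccc2)cc1OCc1ccccc1 | intermediate
6 | 2,4-bis(benzyloxy)-6-bromophenol | Oc1c(Br)cc(OCc2ccccc2)cc1OCc1ccccc1 | intermediate
7 | 1,5-bis(benzyloxy)-3-bromo-2-methoxybenzene | COc1c(Br)cc(OCc2ccccc2)cc1OCc1ccccc1 | intermediate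
8 | [3,5-bis(benzyloxy)-2-methoxyphenyl]lithium | [Li]c1cc(OCc2ccccc2)cc(OCc2ccccc2)c1OC | intermediate
9 | 3,5-bis(benzyloxy)-2-methoxybenzoic acid | COc1c(C(=O)O)cc(OCc2ccccc2)cc1OCc1ccccc1 | intermediate
10 | 3,5-bis(benzyloxy)-2-methoxybenzoyl chloride | COc1c(C(=O)Cl)cc(OCc2ccccc2)cc1OCc1ccccc1 | intermediate
11 | (E)-4-methoxybut-3-en-2-one | CO/C=C/C(C)=O | starting material
12 | lithium (3E)-4-methoxybuta-1,3-dien-2-olate | [Li]OC(=C)/C=C/OC | intermediate
13 | (4E)-1-[3,5-bis(benzyloxy)-2-methoxyphenyl]-5-methoxypent-4-ene-1,3-dione | CO/C=C/C(=O)CC(=O)c1cc(OCc2ccccc2)cc(OCc2ccccc2)c1OC | intermediate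
14 | 2-[3,5-bis(benzyloxy)-2-methoxyphenyl]-4H-pyran-4-one | O=c1ccoc(-c2cc(OCc3ccccc3)cc(OCc3ccccc3)c2OC)c1 | intermediate
15 | chloro{6-[3,5-bis(benzyloxy)-2-methoxyphenyl]-4-oxo-4H-pyran-2-yl}zinc (as its LiCl complex) | Cl[Zn]c1cc(=O)cc(-c2cc(OCc3ccccc3)cc(OCc3ccccc3)c2OC)o1 | intermediate
16 | 2-[3,5-bis(benzyloxy)-2-methoxyphenyl]-6-iodo-4H-pyran-4-one | Ic1cc(=O)cc(-c2cc(OCc3ccccc3)cc(OCc3ccccc3)c2OC)o1 | intermediate
17 | 2-[3,5-bis(benzyloxy)-2-methoxyphenyl]-6-(trimethylstannyl)-4H-pyran-4-one | C[Sn](C)(C)c1cc(=O)cc(-c2cc(OCc3ccccc3)cc(OCc3ccccc3)c2OC)o1 | intermediate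
18 | dimethyl squarate (3,4-dimethoxycyclobut-3-ene-1,2-dione) | COC1=C(OC)C(=O)C1=O | starting material
19 | 4-hydroxy-2,3-dimethoxycyclobut-2-en-1-one (racemic) | COC1=C(OC)C(O)C1=O | intermediate
20 | 4-chloro-2,3-dimethoxycyclobut-2-en-1-one (racemic) | COC1=C(OC)C(Cl)C1=O | intermediate
21 | 4-{6-[3,5-bis(benzyloxy)-2-methoxyphenyl]-4-oxo-4H-pyran-2-yl}-2,3-dimethoxycyclobut-2-en-1-one (racemic) | COC1=C(OC)C(c2cc(=O)cc(-c3cc(OCc4ccccc4)cc(OCc4ccccc4)c3OC)o2)C1=O | intermediate
22 | (3E)-4-{6-[3,5-bis(benzyloxy)-2-methoxyphenyl]-4-oxo-4H-pyran-2-yl}-2,3-dimethoxybuta-1,3-dien-1-one (pyranonyl cis to the ketene) | O=C=C(OC)/C(OC)=C\c1cc(=O)cc(-c2cc(OCc3ccccc3)cc(OCc3ccccc3)c2OC)o1 | intermediate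
23 | 2-[3,5-bis(benzyloxy)-2-methoxyphenyl]-6,7-dimethoxy-4aH-chromene-4,5-dione (racemic at C4a) | COC1=C(OC)C(=O)C2C(=O)C=C(-c3cc(OCc4ccccc4)cc(OCc4ccccc4)c3OC)OC2=C1 | intermediate
24 | 2-[3,5-bis(benzyloxy)-2-methoxyphenyl]-5-hydroxy-6,7-dimethoxy-4H-chromen-4-one | COc1cc2oc(-c3cc(OCc4ccccc4)cc(OCc4ccccc4)c3OC)cc(=O)c2c(O)c1OC | intermediate
25 | 2-(3,5-dihydroxy-2-methoxyphenyl)-5-hydroxy-6,7-dimethoxy-4H-chromen-4-one | COc1cc2oc(-c3cc(O)cc(O)c3OC)cc(=O)c2c(O)c1OC | target

**Step count**

Total: 14 steps. Longest linear sequence: 12 steps (steps 1–9, then 12, 13, 14); steps 10 and 11 form the two-step side branch.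

**Steps most likely to fail**

1. Step 13 (ring expansion). The dienylketene may close only slowly onto the push–pull C=C bond of the pyranone, so that ketene dimerisation, capture by traces of nucleophile or decomposition of the strained ring wins. The fallback is a classical flavone assembly that buys in ring A. It sets out from acid chloride 10, which acylates commercial 1-(6-hydroxy-2,3,4-trimethoxyphenyl)ethan-1-one F1 (pyridine, CH2Cl2) to give 2-acetyl-3,4,5-trimethoxyphenyl 3,5-bis(benzyloxy)-2-methoxybenzoate F2. Baker–Venkataraman acyl migration (KOH, pyridine, 50 °C) should give 1-[3,5-bis(benzyloxy)-2-methoxyphenyl]-3-(6-hydroxy-2,3,4-trimethoxyphenyl)propane-1,3-dione F3. Acid-catalysed cyclodehydration (p-toluenesulfonic acid cat., toluene, 90 °C) should give 2-[3,5-bis(benzyloxy)-2-methoxyphenyl]-5,6,7-trimethoxy-4H-chromen-4-one F4. Hydrogenolysis (H2, palladium on carbon) should give 2-(3,5-dihydroxy-2-methoxyphenyl)-5,6,7-trimethoxy-4H-chromen-4-one F5. BCl3 (CH2Cl2, −20 to 0 °C) should then cleave only the 5-methyl ether, which is chelated to the C4 carbonyl, and the sequence comes back to the route at target 25.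

2. Step 11 (chlorination). Activation of the hydroxyl may ionise C4 with help from the C2 methoxy group, followed by loss of chloromethane to a cyclobutenedione, or the chloride may hydrolyse during handling. The fallback sets out from alcohol 19 and avoids a halide altogether: acetylation (Ac2O, pyridine, 0 °C) gives 2,3-dimethoxy-4-oxocyclobut-2-en-1-yl acetate F6. This allylic ester is coupled with stannane 17 under palladium catalysis (Pd2(dba)3, tri(2-furyl)phosphine, LiCl, DMF, 25 °C) and the route is rejoined at 21.

3. Step 12 (Stille coupling). Tin-to-palladium transfer from the electron-poor stannylpyranone may be slow, so that protodestannylation of 17 and decomposition of chloride 20 compete. The fallback sets out from pyranone 14: zinc reagent 15, generated as in step 8, is coupled directly with chloride 20 in a Negishi reaction (Pd2(dba)3, tri(2-furyl)phosphine, THF, 0 to 25 °C) and returns to the route at 21. It makes no new compound (F0) and bypasses the iodide and the stannane.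

**Further compounds**

F1 | step 13 | 1-(6-hydroxy-2,3,4-trimethoxyphenyl)ethan-1-one (purchased) | CC(=O)c1c(O)cc(OC)c(OC)c1OC
F2 | step 13 | 2-acetyl-3,4,5-trimethoxyphenyl 3,5-bis(benzyloxy)-2-methoxybenzoate | CC(=O)c1c(OC(=O)c2cc(OCc3ccccc3)cc(OCc3ccccc3)c2OC)cc(OC)c(OC)c1OC
F3 | step 13 | 1-[3,5-bis(benzyloxy)-2-methoxyphenyl]-3-(6-hydroxy-2,3,4-trimethoxyphenyl)propane-1,3-dione | COc1cc(O)c(C(=O)CC(=O)c2cc(OCc3ccccc3)cc(OCc3ccccc3)c2OC)c(OC)c1OC
F4 | step 13 | 2-[3,5-bis(benzyloxy)-2-methoxyphenyl]-5,6,7-trimethoxy-4H-chromen-4-one | COc1cc2oc(-c3cc(OCc4ccccc4)cc(OCc4ccccc4)c3OC)cc(=O)c2c(OC)c1OC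
F5 | step 13 | 2-(3,5-dihydroxy-2-methoxyphenyl)-5,6,7-trimethoxy-4H-chromen-4-one | COc1cc2oc(-c3cc(O)cc(O)c3OC)cc(=O)c2c(OC)c1OC
F6 | step 11 | 2,3-dimethoxy-4-oxocyclobut-2-en-1-yl acetate | COC1=C(OC)C(OC(C)=O)C1=O
F0 | step 12 | none | none
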